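A direct plan would make the chalcone helichrysetin (A1) and racemic (E)-1,7-bis(4-hydroxyphenyl)hept-1-en-3-ol (A2) and would join them last by an acid-catalysed dehydrative Friedel–Crafts alkylation of A1 at C3′ through the quinone methide A3. Its weakest steps would be: the face-selective attack on planar A3, because the only stereocentre would rest on a chiral acid acting on a substrate class without precedent; the site selection on ring A, because C5′ and the phenol oxygens would compete with C3′; and the ionisation of A2, because the same acid could send A3 to elimination or oligomers and could re-ionise the product.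

The route cuts C3–C4 of the heptenyl chain instead of the ring A–C3 bond. Because C1=C2 lies two atoms from C4, a carbonyl at C5 makes C5(=O)–C4–C3–C2=C1 a Claisen retron. Ester 13, with ring A on the alkene terminus and C5–C7 in its acyl part, is methylenated and heated: one [3,3] shift forms C3–C4, relays the reagent-set carbinol configuration to benzylic C3 and creates the (E)-C1=C2 styrene. No cation is attacked, so neither facial nor site selection on ring A arises: C3′ enters as the formyl carbon of a symmetric aldehyde, and bromine marks C1′ on one of two equivalent positions.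

Key step: step 9

Remark: C1–C7 number the heptenyl chain (C3 is the stereocentre) and primed locants number ring A of the chalcone; in the oxazaborolidine reduction the aryl group of enone 8 is assumed to act as the larger carbonyl substituent.

Step 1
Reactants: 1 5-methoxyresorcinol
Product: 2 1-methoxy-3,5-bis(methoxymethoxy)benzene
Conditions: NaH, MOMCl, DMF, 0 °C to rt
Reagents that add atoms: chloromethyl methyl ether (MOMCl), COCCl
Why: Williamson-type O-alkylation of both phenoxides gives the bis-MOM ether, which is needed as a base-stable protecting group and as the director for step 2.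

Step 2
Reactants: 2 1-methoxy-3,5-bis(methoxymethoxy)benzene
Product: 4 4-methoxy-2,6-bis(methoxymethoxy)benzaldehyde, via aryllithium 3 (not isolated)
Conditions: n-BuLi, TMEDA, THF, 0 °C; DMF, −78 °C to rt; aq NH4Cl
Reagents that add atoms: N,N-dimethylformamide, CN(C)C=O
Why: Directed ortho-metalation: the position between the two MOM ethers is doubly chelated and MOM is a stronger director than methoxy, so lithiation and formylation should place the aldehyde carbon (the future C3) on the symmetry axis of ring A.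

Step 3
Reactants: 4 4-methoxy-2,6-bis(methoxymethoxy)benzaldehyde
Product: 5 3-bromo-4-methoxy-2,6-bis(methoxymethoxy)benzaldehyde
Conditions: NBS (1.0 equiv), MeCN, 0 °C
Reagents that add atoms: N-bromosuccinimide, O=C1CCC(=O)N1Br
Why: Electrophilic aromatic bromination: the two free positions of 4 are equivalent by symmetry and each is activated by three oxygens, so one equivalent of NBS can give only one monobromide, which marks the future C1′.

Step 4
Reactants: 6 4′-hydroxyacetophenone
Product: 7 4′-(methoxymethoxy)acetophenone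
Conditions: MOMCl, iPr2NEt, CH2Cl2, 0 °C to rt
Reagents that add atoms: chloromethyl methyl ether (MOMCl), COCCl
Why: O-alkylation of the acidic phenol gives the MOM ether needed for the strongly basic steps that follow.

Step 5
Reactants: 5 3-bromo-4-methoxy-2,6-bis(methoxymethoxy)benzaldehyde; 7 4′-(methoxymethoxy)acetophenone
Product: 8 (E)-3-[3-bromo-4-methoxy-2,6-bis(methoxymethoxy)phenyl]-1-[4-(methoxymethoxy)phenyl]prop-2-en-1-one
Conditions: KOH, EtOH/H2O, rt
Reagents that add atoms: none
Why: Claisen–Schmidt condensation of a non-enolisable aldehyde with a methyl ketone gives the (E)-enone as the conjugated, thermodynamic product, and MOM ethers and the aryl bromide are inert to hydroxide.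

Step 6
Reactants: 8 (E)-3-[3-bromo-4-methoxy-2,6-bis(methoxymethoxy)phenyl]-1-[4-(methoxymethoxy)phenyl]prop-2-en-1-one
Product: 9 (1S,2E)-3-[3-bromo-4-methoxy-2,6-bis(methoxymethoxy)phenyl]-1-[4-(methoxymethoxy)phenyl]prop-2-en-1-ol
Conditions: (R)-2-methyl-CBS-oxazaborolidine (20 mol%), catecholborane, toluene, −78 °C; MeOH; aq NaOH wash; Et3N-deactivated SiO2
Reagents that add atoms: none
Why: Corey–Bakshi–Shibata reduction: hydride is delivered within the ketone–oxazaborolidine complex to one carbonyl face (1,2-reduction), and with the aryl group as the larger substituent the (R)-catalyst should set the (S)-carbinol, in the same sense as acetophenone gives (S)-1-phenylethanol.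

Step 7
Reactants: 10 3-(4-hydroxyphenyl)propanoic acid
Product: 12 3-[4-(methoxymethoxy)phenyl]propanoic acid, via bis-MOM ester 11 (not isolated)
Conditions: MOMCl, iPr2NEt, CH2Cl2, 0 °C to rt; then LiOH, THF/MeOH/H2O, rt; cold dilute HCl to pH 4
Reagents that add atoms: chloromethyl methyl ether (MOMCl), COCCl
Why: Exhaustive O-alkylation followed by saponification of the labile MOM ester leaves the aryl MOM ether and frees the acid that carries C5–C7.

Step 8
Reactants: 9 (1S,2E)-3-[3-bromo-4-methoxy-2,6-bis(methoxymethoxy)phenyl]-1-[4-(methoxymethoxy)phenyl]prop-2-en-1-ol; 12 3-[4-(methoxymethoxy)phenyl]propanoic acid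
Product: 13 (1S,2E)-3-[3-bromo-4-methoxy-2,6-bis(methoxymethoxy)phenyl]-1-[4-(methoxymethoxy)phenyl]prop-2-en-1-yl 3-[4-(methoxymethoxy)phenyl]propanoate
Conditions: DCC, DMAP, CH2Cl2, 0 °C
Reagents that add atoms: none
Why: Steglich esterification under basic, non-ionising conditions acylates the oxygen without touching the C–O bond, so the (S)-configuration is kept.

Step 9
Reactants: 13 (1S,2E)-3-[3-bromo-4-methoxy-2,6-bis(methoxymethoxy)phenyl]-1-[4-(methoxymethoxy)phenyl]prop-2-en-1-yl 3-[4-(methoxymethoxy)phenyl]propanoate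
Product: 15 (5R,6E)-5-[3-bromo-4-methoxy-2,6-bis(methoxymethoxy)phenyl]-1,7-bis[4-(methoxymethoxy)phenyl]hept-6-en-3-one, via allyl vinyl ether 14 (not isolated)
Conditions: Cp2Ti(μ-Cl)(μ-CH2)AlMe2 (Tebbe reagent), pyridine, THF/toluene, −40 to 0 °C; aq NaOH, filtration through basic Al2O3; then toluene, 2,6-lutidine (5 mol%), 100 °C
Reagents that add atoms: Tebbe reagent Cp2Ti(μ-Cl)(μ-CH2)AlMe2, C[Al-]1(C)C[Ti]([Cl+]1)(C1C=CC=C1)C1C=CC=C1
Why: Methylenation of the ester carbonyl at low temperature gives allyl vinyl ether 14 (its CH2 becomes C4) before any ketone can meet the reagent, and on heating 14 undergoes a concerted, suprafacial Claisen [3,3] rearrangement through a chair transition state; the closest known types are ester methylenation–Claisen sequences and the 1,3-chirality transfer in Claisen rearrangements of secondary (E)-allylic alcohols. No ring is closed, the six-membered array O–C1–C2=C3···CH2=C exists only in the transition state. The new stereocentre C3 (C5 of 15) is controlled by the C1 carbinol: with the 4-(methoxymethoxy)phenyl group equatorial, the methylene carbon is delivered to the alkene face syn to the departing oxygen, which turns (S)-C1 into (R)-C3 and fixes the new C1=C2 bond as E. The step needs the concerted path to outrun ionisation of the doubly benzylic C–O bond to a diarylallyl cation and an enolate, which would scramble configuration and the site of C–C bond formation. A non-polar, amine-buffered medium, the removal of all Lewis acid in the basic quench and the acceleration of the shift by the aryl group on the bond-breaking carbon should secure this. The 2,6-disubstituted ring A on the bond-forming terminus may slow the shift but cannot divert it, since the reaction is intramolecular.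

Step 10
Reactants: 15 (5R,6E)-5-[3-bromo-4-methoxy-2,6-bis(methoxymethoxy)phenyl]-1,7-bis[4-(methoxymethoxy)phenyl]hept-6-en-3-one
Product: 17 2-bromo-1-methoxy-3,5-bis(methoxymethoxy)-4-{(1E,3R)-1,7-bis[4-(methoxymethoxy)phenyl]hept-1-en-3-yl}benzene, via tosylhydrazone 16 (not isolated)
Conditions: TsNHNH2, EtOH, 50 °C; then catecholborane, CHCl3, 0 °C; NaOAc·3H2O, reflux
Reagents that add atoms: none
Why: Tosylhydrazone formation and hydride reduction with catecholborane, then base-induced loss of sulfinate and N2 (a mild Wolff–Kishner-type deoxygenation), turns the isolated C5 ketone into CH2 under conditions that leave the aryl bromide, the styrene, the MOM ethers and the non-enolisable C3 centre alone.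

Step 11
Reactants: 18 4-hydroxybenzaldehyde
Product: 19 4-(methoxymethoxy)benzaldehyde
Conditions: MOMCl, iPr2NEt, CH2Cl2, 0 °C to rt
Reagents that add atoms: chloromethyl methyl ether (MOMCl), COCCl
Why: O-alkylation of the acidic phenol gives the MOM ether of the future chalcone ring B.

Step 12
Reactants: 19 4-(methoxymethoxy)benzaldehyde; 20 diethyl {2-[methoxy(methyl)amino]-2-oxoethyl}phosphonate
Product: 21 (E)-N-methoxy-3-[4-(methoxymethoxy)phenyl]-N-methylprop-2-enamide
Conditions: NaH, THF, 0 °C to rt
Reagents that add atoms: none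
Why: Horner–Wadsworth–Emmons olefination with a stabilised phosphonate anion gives the (E)-cinnamoyl Weinreb amide.

Step 13
Reactants: 17 2-bromo-1-methoxy-3,5-bis(methoxymethoxy)-4-{(1E,3R)-1,7-bis[4-(methoxymethoxy)phenyl]hept-1-en-3-yl}benzene; 21 (E)-N-methoxy-3-[4-(methoxymethoxy)phenyl]-N-methylprop-2-enamide
Product: 23 (2E)-1-{3-[(1E,3R)-1,7-bis[4-(methoxymethoxy)phenyl]hept-1-en-3-yl]-6-methoxy-2,4-bis(methoxymethoxy)phenyl}-3-[4-(methoxymethoxy)phenyl]prop-2-en-1-one, via aryllithium 22 (not isolated)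
Conditions: n-BuLi (1.05 equiv), THF, −78 °C; then 21, −78 to −30 °C; aq NH4Cl
Reagents that add atoms: none
Why: Bromine–lithium exchange at −78 °C is faster than any deprotonation, the aryllithium is held by the flanking MOM and methoxy oxygens, and its addition to the Weinreb amide stops at the chelated tetrahedral adduct (Weinreb ketone synthesis), which gives the (E)-chalcone on work-up without change at C3.

Step 14
Reactants: 23 (2E)-1-{3-[(1E,3R)-1,7-bis[4-(methoxymethoxy)phenyl]hept-1-en-3-yl]-6-methoxy-2,4-bis(methoxymethoxy)phenyl}-3-[4-(methoxymethoxy)phenyl]prop-2-en-1-one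
Product: 25 target, via pentakis(trimethylsilyl) ether 24 (not isolated)
Conditions: TMSOTf (15 equiv), 2,2′-bipyridyl (20 equiv), MeCN, 0 °C to rt; then H2O, rt
Reagents that add atoms: none
Why: Silyl triflate/2,2′-bipyridyl cleavage of aryl MOM ethers (exchange to aryl silyl ethers, then hydrolysis) works without strong protic acid, so the acid-labile ring A–C3 bond, the styrene and the 2′-hydroxychalcone (flavanone closure) should be spared and no stereocentre is touched.

**Compound list**
1 | 5-methoxyresorcinol (5-methoxybenzene-1,3-diol) | COc1cc(O)cc(O)c1 | starting material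
2 | 1-methoxy-3,5-bis(methoxymethoxy)benzene | COCOc1cc(OC)cc(OCOC)c1 | intermediate
3 | [4-methoxy-2,6-bis(methoxymethoxy)phenyl]lithium | [Li]c1c(OCOC)cc(OC)cc1OCOC | intermediate (not isolated)
4 | 4-methoxy-2,6-bis(methoxymethoxy)benzaldehyde | O=Cc1c(OCOC)cc(OC)cc1OCOC | intermediate
5 | 3-bromo-4-methoxy-2,6-bis(methoxymethoxy)benzaldehyde | O=Cc1c(OCOC)cc(OC)c(Br)c1OCOC | intermediate
6 | 4′-hydroxyacetophenone | CC(=O)c1ccc(O)cc1 | starting material
7 | 4′-(methoxymethoxy)acetophenone | CC(=O)c1ccc(OCOC)cc1 | intermediate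
8 | (E)-3-[3-bromo-4-methoxy-2,6-bis(methoxymethoxy)phenyl]-1-[4-(methoxymethoxy)phenyl]prop-2-en-1-one | O=C(/C=C/c1c(OCOC)cc(OC)c(Br)c1OCOC)c1ccc(OCOC)cc1 | intermediate
9 | (1S,2E)-3-[3-bromo-4-methoxy-2,6-bis(methoxymethoxy)phenyl]-1-[4-(methoxymethoxy)phenyl]prop-2-en-1-ol | O[C@H](c1ccc(OCOC)cc1)/C=C/c1c(OCOC)cc(OC)c(Br)c1OCOC | intermediate
10 | 3-(4-hydroxyphenyl)propanoic acid | OC(=O)CCc1ccc(O)cc1 | starting material
11 | methoxymethyl 3-[4-(methoxymethoxy)phenyl]propanoate | COCOC(=O)CCc1ccc(OCOC)cc1 | intermediate (not isolated)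
12 | 3-[4-(methoxymethoxy)phenyl]propanoic acid | OC(=O)CCc1ccc(OCOC)cc1 | intermediate
13 | (1S,2E)-3-[3-bromo-4-methoxy-2,6-bis(methoxymethoxy)phenyl]-1-[4-(methoxymethoxy)phenyl]prop-2-en-1-yl 3-[4-(methoxymethoxy)phenyl]propanoate | O=C(CCc1ccc(OCOC)cc1)O[C@H](c1ccc(OCOC)cc1)/C=C/c1c(OCOC)cc(OC)c(Br)c1OCOC | intermediate
14 | allyl vinyl ether: 2-bromo-1-methoxy-3,5-bis(methoxymethoxy)-4-[(1E,3S)-3-[4-(methoxymethoxy)phenyl]-3-({4-[4-(methoxymethoxy)phenyl]but-1-en-2-yl}oxy)prop-1-en-1-yl]benzene | C=C(CCc1ccc(OCOC)cc1)O[C@H](c1ccc(OCOC)cc1)/C=C/c1c(OCOC)cc(OC)c(Br)c1OCOC | intermediate (not isolated)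
15 | (5R,6E)-5-[3-bromo-4-methoxy-2,6-bis(methoxymethoxy)phenyl]-1,7-bis[4-(methoxymethoxy)phenyl]hept-6-en-3-one | COCOc1cc(OC)c(Br)c(OCOC)c1[C@@H](/C=C/c1ccc(OCOC)cc1)CC(=O)CCc1ccc(OCOC)cc1 | intermediate
16 | 4-methylbenzenesulfonylhydrazone of ketone 15 | COCOc1cc(OC)c(Br)c(OCOC)c1[C@@H](/C=C/c1ccc(OCOC)cc1)CC(CCc1ccc(OCOC)cc1)=NNS(=O)(=O)c1ccc(C)cc1 | intermediate (not isolated)
17 | 2-bromo-1-methoxy-3,5-bis(methoxymethoxy)-4-{(1E,3R)-1,7-bis[4-(methoxymethoxy)phenyl]hept-1-en-3-yl}benzene | COCOc1cc(OC)c(Br)c(OCOC)c1[C@@H](/C=C/c1ccc(OCOC)cc1)CCCCc1ccc(OCOC)cc1 | intermediate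
18 | 4-hydroxybenzaldehyde | O=Cc1ccc(O)cc1 | starting material
19 | 4-(methoxymethoxy)benzaldehyde | O=Cc1ccc(OCOC)cc1 | intermediate
20 | diethyl {2-[methoxy(methyl)amino]-2-oxoethyl}phosphonate | CCOP(=O)(CC(=O)N(C)OC)OCC | starting material
21 | (E)-N-methoxy-3-[4-(methoxymethoxy)phenyl]-N-methylprop-2-enamide | CON(C)C(=O)/C=C/c1ccc(OCOC)cc1 | intermediate
22 | aryllithium from 17 (lithium in place of bromine at C1′) | COCOc1cc(OC)c([Li])c(OCOC)c1[C@@H](/C=C/c1ccc(OCOC)cc1)CCCCc1ccc(OCOC)cc1 | intermediate (not isolated)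
23 | (2E)-1-{3-[(1E,3R)-1,7-bis[4-(methoxymethoxy)phenyl]hept-1-en-3-yl]-6-methoxy-2,4-bis(methoxymethoxy)phenyl}-3-[4-(methoxymethoxy)phenyl]prop-2-en-1-one | COCOc1cc(OC)c(C(=O)/C=C/c2ccc(OCOC)cc2)c(OCOC)c1[C@@H](/C=C/c1ccc(OCOC)cc1)CCCCc1ccc(OCOC)cc1 | intermediate
24 | pentakis(trimethylsilyl) ether of the target | COc1cc(O[Si](C)(C)C)c([C@@H](/C=C/c2ccc(O[Si](C)(C)C)cc2)CCCCc2ccc(O[Si](C)(C)C)cc2)c(O[Si](C)(C)C)c1C(=O)/C=C/c1ccc(O[Si](C)(C)C)cc1 | intermediate (not isolated)
25 | (2E)-1-{2,4-dihydroxy-3-[(1E,3R)-1,7-bis(4-hydroxyphenyl)hept-1-en-3-yl]-6-methoxyphenyl}-3-(4-hydroxyphenyl)prop-2-en-1-one | COc1cc(O)c([C@@H](/C=C/c2ccc(O)cc2)CCCCc2ccc(O)cc2)c(O)c1C(=O)/C=C/c1ccc(O)cc1 | target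

Total step count: 14. Longest linear sequence: 10 steps (1, 2, 3, 5, 6, 8, 9, 10, 13, 14).

Steps most likely to fail, each with one fallback:

Step 9. The ester or the allyl vinyl ether may ionise at the doubly benzylic C–O bond before or instead of the concerted shift. This would erode the chirality transfer and give the isomer alkylated at C1. Methylenation of the hindered ester may also stay incomplete. The fallback forms the C2–C3 bond instead. It sets out from 5: a Claisen–Schmidt condensation with 4-[4-(methoxymethoxy)phenyl]butan-2-one F1 (raspberry ketone protected with MOMCl) would give (E)-1-[3-bromo-4-methoxy-2,6-bis(methoxymethoxy)phenyl]-5-[4-(methoxymethoxy)phenyl]pent-1-en-3-one F2. A rhodium-catalysed asymmetric Hayashi–Miyaura 1,4-addition of (E)-2-{2-[4-(methoxymethoxy)phenyl]ethenyl}-4,4,5,5-tetramethyl-1,3,2-dioxaborolane F3 would follow ([Rh(C2H4)2Cl]2 with a chiral diene ligand, KOH, dioxane/H2O). F3 would be made from 19 by boron–Wittig olefination with bis(pinacolatoboryl)methane and LiTMP. The fallback comes back to the route at ketone 15.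

Step 6. Facial selectivity may be poor on a push–pull aryl alkenyl ketone, conjugate reduction may compete, and the labile carbinol may undergo 1,3-transposition during isolation. The fallback builds the carbinol by C–C bond formation and sets out from 5. Ohira–Bestmann homologation (dimethyl (1-diazo-2-oxopropyl)phosphonate, K2CO3, MeOH) would give 2-bromo-4-ethynyl-1-methoxy-3,5-bis(methoxymethoxy)benzene F4. Hydroboration with dicyclohexylborane would give the (E)-alkenyldicyclohexylborane F5, and boron-to-zinc exchange with Et2Zn the (E)-alkenyl(ethyl)zinc F6. Its amino-alcohol-catalysed addition to aldehyde 19 ((−)-3-exo-morpholinoisoborneol, toluene, −10 °C) should give the (S)-carbinol directly, so the fallback comes back at 9.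

Step 13. The aryllithium may deprotonate the benzylic and allylic C3–H, which would racemise C3, or it may add too slowly to the amide and end as the protodebrominated arene. The fallback avoids any strong base after C3 is set and sets out from 17. Stille coupling with tributyl(1-ethoxyvinyl)stannane (Pd(PPh3)4, toluene, 100 °C) would give the 1-ethoxyvinyl arene F7. Hydrolysis on oxalic acid-treated wet SiO2 would give the methyl ketone F8. A Claisen–Schmidt condensation of F8 with 19 (KOH, EtOH, rt) would come back to the route at 23.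

Further compounds
F1 | step 9 | 4-[4-(methoxymethoxy)phenyl]butan-2-one | CC(=O)CCc1ccc(OCOC)cc1
F2 | step 9 | (E)-1-[3-bromo-4-methoxy-2,6-bis(methoxymethoxy)phenyl]-5-[4-(methoxymethoxy)phenyl]pent-1-en-3-one | O=C(/C=C/c1c(OCOC)cc(OC)c(Br)c1OCOC)CCc1ccc(OCOC)cc1
F3 | step 9 | (E)-2-{2-[4-(methoxymethoxy)phenyl]ethenyl}-4,4,5,5-tetramethyl-1,3,2-dioxaborolane | COCOc1ccc(/C=C/B2OC(C)(C)C(C)(C)O2)cc1
F4 | step 6 | 2-bromo-4-ethynyl-1-methoxy-3,5-bis(methoxymethoxy)benzene | C#Cc1c(OCOC)cc(OC)c(Br)c1OCOC
F5 | step 6 | (E)-{2-[3-bromo-4-methoxy-2,6-bis(methoxymethoxy)phenyl]ethenyl}dicyclohexylborane | COCOc1cc(OC)c(Br)c(OCOC)c1/C=C/B(C1CCCCC1)C1CCCCC1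
F6 | step 6 | (E)-{2-[3-bromo-4-methoxy-2,6-bis(methoxymethoxy)phenyl]ethenyl}(ethyl)zinc | CC[Zn]/C=C/c1c(OCOC)cc(OC)c(Br)c1OCOC
F7 | step 13 | 2-(1-ethoxyethenyl)-1-methoxy-3,5-bis(methoxymethoxy)-4-{(1E,3R)-1,7-bis[4-(methoxymethoxy)phenyl]hept-1-en-3-yl}benzene | COCOc1cc(OC)c(C(=C)OCC)c(OCOC)c1[C@@H](/C=C/c1ccc(OCOC)cc1)CCCCc1ccc(OCOC)cc1
F8 | step 13 | 1-{3-[(1E,3R)-1,7-bis[4-(methoxymethoxy)phenyl]hept-1-en-3-yl]-6-methoxy-2,4-bis(methoxymethoxy)phenyl}ethan-1-one | COCOc1cc(OC)c(C(C)=O)c(OCOC)c1[C@@H](/C=C/c1ccc(OCOC)cc1)CCCCc1ccc(OCOC)cc1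
A1 | direct plan | helichrysetin [(E)-1-(2,4-dihydroxy-6-methoxyphenyl)-3-(4-hydroxyphenyl)prop-2-en-1-one] | COc1cc(O)cc(O)c1C(=O)/C=C/c1ccc(O)cc1
A2 | direct plan | racemic (E)-1,7-bis(4-hydroxyphenyl)hept-1-en-3-ol | OC(/C=C/c1ccc(O)cc1)CCCCc1ccc(O)cc1
A3 | direct plan | 4-[(2E)-7-(4-hydroxyphenyl)hept-2-en-1-ylidene]cyclohexa-2,5-dien-1-one (dienyl para-quinone methide) | O=C1C=CC(=C/C=C/CCCCc2ccc(O)cc2)C=C1
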